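The numbers in the tables come from a simulation for an exercise; noise was put on by code.

At early times the two earlier runs already stand about where they end: epsilon's first reading, at 0.250 min, looks like its last, and zeta behaves the same way.

| setting | epsilon | zeta | east | south | south-east | north-west | north-east |
|---|---|---|---|---|---|---|---|
| Z | 5.2 mM | 25 mM | 10 mM | 12 mM | 6.0 mM | 20 mM | 30 mM |
| G | 1.5 equiv | 1.5 equiv | 1.50 equiv | 1.50 equiv | 1.50 equiv | 1.50 equiv | 1.50 equiv |
| Q | 1 mol% | 1 mol% | 1 mol% | 1 mol% | 1 mol% | 1 mol% | 1 mol% |
| remark | run made earlier | run made earlier |  |  |  |  |  |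
| time |  |  | 6.0 min | 6.0 min | 6.0 min | 6.0 min | 6.0 min |

| run | time / min | D / % | Z / % |
|---|---|---|---|
| epsilon | 0.250 | 11 | 88 |
| epsilon | 0.667 | 7 | 89 |
| epsilon | 1.33 | 13 | 89 |
| epsilon | 2.00 | 10 | 89 |
| epsilon | 2.50 | 12 | 90 |
| epsilon | 3.00 | 13 | 89 |
| epsilon | 4.00 | 10 | 91 |
| zeta | 0.667 | 34 | 65 |
| zeta | 1.33 | 34 | 66 |
| zeta | 2.00 | 33 | 68 |
| zeta | 2.50 | 33 | 63 |
| zeta | 3.00 | 35 | 64 |
| zeta | 4.00 | 37 | 62 |

(readings scatter by 1.5 percentage points)

1. ranking by amount of D, in percent of the Z charged, from high to low, at 6.0 min (east / south / south-east / north-west / north-east)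
2. the same order at 80 s (east / south / south-east / north-west / north-east)
3. the amount of D, in percent of the Z charged of the flask you put first, at 6.0 min
4. the amount of D, in percent of the Z charged of the flask you put last, at 6.0 min

- the numbers in the tables scatter by 1.5 percentage points (one standard deviation)

I read the tables column against column. In epsilon D averages 10.9% and Z 89.3%. In zeta D averages 34.3% and Z 64.7%. So the readings of D and Z together come close to the charge in both runs, and zeta's fraction made is larger at the same equivalents and loading.

The fraction made tells me little by itself, so I work with the fractions left. I take Z as read, and G as the charged equivalents minus D; this is a reckoned figure, for the tables have no column of G. Fraction of D over Z left, over G left, over the charged cZ gives 0.0168 mM⁻¹ in epsilon and 0.0184 mM⁻¹ in zeta, close for a scatter of 1.5 percentage points. Their mean is the stall quotient, 0.0176 mM⁻¹.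

Solving that quotient for D, I get 37.3% in north-east and 12.7% in south-east. Since epsilon stands by 0.250 min, well before 80 s, I expect the same ranking at both times.

The forecast says “these look like equilibrium plateaus”. It ranks north-east > north-west > south > east > south-east at 6.0 min and north-east > north-west > south > east > south-east at 80 s, with 37% (35% to 40%) first and 12.6% (11.3% to 14%) last.

The flasks rank north-east > north-west > south > east > south-east at 6.0 min and north-east > north-west > south > east > south-east at 80 s, with north-east at 37.7% and south-east at 12.4%.

    L → Q + D (k = 14.0 s⁻¹)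
    Q ⇌ J (K = 0.943, k = 0.0232 s⁻¹)
    Z + E → L (k = 21200 M⁻¹ s⁻¹)
    G → X (k = 0.379 s⁻¹)
    G + Q ⇌ E (K = 17.0 M⁻¹, k = 1180 M⁻¹ s⁻¹)

The stall quotient is a ruler, not an equilibrium constant. South-east's result gives 0.0172 mM⁻¹, yet its unbound G stands at 0% of the charge at 6.00 min, so the cG counted is not in that flask. The neighbour of south-east with 2.4 mM of Z gives 4.01% where the quotient promises 5.74%. In north-east D stops because G turns into X: with that step taken away, that flask goes from 37.7% to 100%.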